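**Plan**
The target is 2,4-dihydroxy-5-methyl-6-(13-methyltetradecyl)benzoic acid, with C1 the ring carbon that bears CO2H.
Cut 1: the C2–OH bond, traced back to C2–H and installed late by the neighbouring carboxyl group.
Cut 2: ring bonds C1–C6 and C2–C3. C1, C2 and the carboxyl leave as methyl propiolate; C3–C6 (H, O, CH3, chain) remain as C3–C6 of a 4-methoxy-5-methyl-6-alkyl-2-pyrone, so only two ring carbons have to be added.
Cut 3: ring bond C5–C6, which divides the pyrone into methyl 3-oxopentanoate (C3, C4, C5 and the C5 methyl) and 14-methylpentadecanoic acid (its carboxyl carbon becomes C6).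
Forward: the chain is joined by γ-acylation of the keto ester dianion, the pyrone ring is closed and O-methylated, the pyrone is turned into the benzene ring by cycloaddition with loss of CO2, and saponification, C2 hydroxylation and O-demethylation finish the route.
Stereochemistry: the target has none (isopropyl chain end); the transient centres (C4 of the diketo ester, bridgeheads of the cycloadduct) disappear in the following step.

Key step: step 5

Remark: ring positions in the discussion use the target numbering (C1 CO2H, C2 OH, C3 H, C4 OH, C5 CH3, C6 chain); 14-methylpentadecanoic acid is assumed to be a purchasable iso-fatty acid.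

**Route**

Step 1
Reactants: 1 14-methylpentadecanoic acid
Product: 2 1-(14-methylpentadecanoyl)-1H-imidazole
Conditions: CDI (1.1 equiv), THF, rt; crude solid taken on after a cold aqueous wash
Reagents that add atoms: 1,1'-carbonyldiimidazole (CDI), O=C(n1ccnc1)n1ccnc1
Why: Carboxyl activation with CDI gives the N-acyl imidazole with loss of CO2 and imidazole, a standard acyl donor for carbanion acylation.

Step 2
Reactants: 2 1-(14-methylpentadecanoyl)-1H-imidazole; 3 methyl 3-oxopentanoate
Product: 5 methyl 4,18-dimethyl-3,5-dioxononadecanoate, via dilithium dienolate 4 (not isolated)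
Conditions: 3 (2.2 equiv), LiN(iPr)2 (LDA, 4.4 equiv), THF, −78 → 0 °C; then 2 (1 equiv), −78 °C → rt; aq. HCl
Reagents that add atoms: none
Why: In this Claisen-type γ-acylation of a β-keto ester dianion the C4 carbanion is the more reactive site and attacks the acyl imidazole, the second equivalent of dianion takes up the acidic proton of the new 3,5-diketo ester, and the C4 centre forms racemic and is removed in step 3.

Step 3
Reactants: 5 methyl 4,18-dimethyl-3,5-dioxononadecanoate
Product: 6 4-hydroxy-5-methyl-6-(13-methyltetradecyl)-2H-pyran-2-one
Conditions: DBU (1.5 equiv), toluene, 80 °C; aq. HCl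
Reagents that add atoms: none
Why: Base-mediated lactonisation, in which the C5 enolate oxygen attacks the methyl ester (6-exo-trig addition–elimination) with loss of methanol, is the usual cyclisation of 3,5-diketo esters to 4-hydroxy-2-pyrones.

Step 4
Reactants: 6 4-hydroxy-5-methyl-6-(13-methyltetradecyl)-2H-pyran-2-one
Product: 7 4-methoxy-5-methyl-6-(13-methyltetradecyl)-2H-pyran-2-one
Conditions: Me2SO4 (1.3 equiv), K2CO3 (2 equiv), acetone, reflux
Reagents that add atoms: dimethyl sulfate, COS(=O)(=O)OC
Why: Williamson-type O-methylation of the vinylogous acid with the hard electrophile dimethyl sulfate and K2CO3 should give the 4-methoxy-2-pyrone and not the 2-methoxy-4-pyrone isomer, as is normal for 4-hydroxy-2-pyrones under these conditions.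

Step 5
Reactants: 7 4-methoxy-5-methyl-6-(13-methyltetradecyl)-2H-pyran-2-one; 8 methyl propiolate
Product: 10 methyl 4-methoxy-3-methyl-2-(13-methyltetradecyl)benzoate, via bicyclic lactone 9 (not isolated)
Conditions: 8 (10 equiv), BHT (cat.), neat, sealed tube, 190 °C
Reagents that add atoms: none
Why: The pyrone acts as a donor-substituted cyclic diene whose C3 and C6 add across the alkyne in a thermal [4+2] cycloaddition to give the 2-oxabicyclo[2.2.2]octa-5,7-dien-3-one 9, and a retro-[4+2] loss of CO2 from 9, driven by aromatisation, releases the benzene ring. The closest known reaction type is the Diels–Alder/decarboxylation sequence of 4-alkoxy-2-pyrones with acetylenic esters to give benzoates. The six-membered carbocycle closes by intermolecular [4+2] annulation that forms C2–C3 and C1–C6 (target numbering) in one pericyclic event, after which the lactone bridge is excised, so the pyrone ring is converted into the arene. No stereocentre survives, because the two bridgehead centres of 9 are fixed relative to each other by the bicycle and both become sp2 when CO2 leaves. The step needs regioselectivity, which should follow from the diene polarisation: C3 is the β-carbon of the C4 enol ether and the vinylogous terminus of the ring-oxygen donor, hence the most nucleophilic end, and it bonds to the unsubstituted electrophilic β-carbon of the propiolate, so the ester carbon joins C6 and ends up para to the methoxy group. Excess alkyne, a radical inhibitor and a sealed vessel are meant to offset the low reactivity of the fully substituted C6 terminus.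

Step 6
Reactants: 10 methyl 4-methoxy-3-methyl-2-(13-methyltetradecyl)benzoate
Product: 11 4-methoxy-3-methyl-2-(13-methyltetradecyl)benzoic acid
Conditions: KOH (5 equiv), MeOH/THF/H2O, 65 °C; then 1 M HCl
Reagents that add atoms: potassium hydroxide, [K+].[OH-]
Why: Saponification (acyl–oxygen cleavage by hydroxide) of a benzoate with a single ortho substituent is routine, and the aryl methyl ether is inert to aqueous base.

Step 7
Reactants: 11 4-methoxy-3-methyl-2-(13-methyltetradecyl)benzoic acid
Product: 12 2-hydroxy-4-methoxy-5-methyl-6-(13-methyltetradecyl)benzoic acid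
Conditions: Pd(OAc)2 (10 mol %), KOAc (2 equiv), O2 (5 atm), DMA, 115 °C; then cold 1 M HCl
Reagents that add atoms: dioxygen, O=O
Why: Carboxylate-directed ortho C–H activation by divalent palladium (acetate-assisted concerted metalation–deprotonation) can only form the five-membered palladacycle at C2, the single free ortho position, and oxygenation of that aryl–palladium bond by O2 gives the phenol, which is the known palladium-catalysed ortho-hydroxylation of benzoic acids.

Step 8
Reactants: 12 2-hydroxy-4-methoxy-5-methyl-6-(13-methyltetradecyl)benzoic acid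
Product: 13 2,4-dihydroxy-5-methyl-6-(13-methyltetradecyl)benzoic acid
Conditions: BBr3 (4 equiv), CH2Cl2, −78 → 0 °C; ice-water quench
Reagents that add atoms: none
Why: Lewis acid ether cleavage with BBr3 (bromide attacks the methyl group of the ether–boron adduct in an SN2 step) frees the C4 phenol, and the low temperature with a cold aqueous quench should keep the acid-sensitive 2,4-dihydroxybenzoic acid from losing CO2.

**Compound list**

1 | 14-methylpentadecanoic acid | OC(=O)CCCCCCCCCCCCC(C)C | starting material
2 | 1-(14-methylpentadecanoyl)-1H-imidazole | O=C(n1ccnc1)CCCCCCCCCCCCC(C)C | intermediate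
3 | methyl 3-oxopentanoate | CCC(=O)CC(=O)OC | starting material
4 | dilithium dienolate (C2,C4-dianion) of methyl 3-oxopentanoate | [Li+].[Li+].C[CH-]C(=O)[CH-]C(=O)OC | intermediate (not isolated)
5 | methyl 4,18-dimethyl-3,5-dioxononadecanoate (racemic at C4, keto–enol mixture) | COC(=O)CC(=O)C(C)C(=O)CCCCCCCCCCCCC(C)C | intermediate
6 | 4-hydroxy-5-methyl-6-(13-methyltetradecyl)-2H-pyran-2-one | CC1=C(CCCCCCCCCCCCC(C)C)OC(=O)C=C1O | intermediate
7 | 4-methoxy-5-methyl-6-(13-methyltetradecyl)-2H-pyran-2-one | COC1=CC(=O)OC(CCCCCCCCCCCCC(C)C)=C1C | intermediate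
8 | methyl propiolate | COC(=O)C#C | starting material
9 | methyl 5-methoxy-6-methyl-1-(13-methyltetradecyl)-3-oxo-2-oxabicyclo[2.2.2]octa-5,7-diene-7-carboxylate (racemic; bridgeheads fixed by the bicycle) | COC(=O)C1=CC2C(OC)=C(C)C1(CCCCCCCCCCCCC(C)C)OC2=O | intermediate (not isolated)
10 | methyl 4-methoxy-3-methyl-2-(13-methyltetradecyl)benzoate | COC(=O)c1ccc(OC)c(C)c1CCCCCCCCCCCCC(C)C | intermediate
11 | 4-methoxy-3-methyl-2-(13-methyltetradecyl)benzoic acid | OC(=O)c1ccc(OC)c(C)c1CCCCCCCCCCCCC(C)C | intermediate
12 | 2-hydroxy-4-methoxy-5-methyl-6-(13-methyltetradecyl)benzoic acid | COc1cc(O)c(C(=O)O)c(CCCCCCCCCCCCC(C)C)c1C | intermediate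
13 | 2,4-dihydroxy-5-methyl-6-(13-methyltetradecyl)benzoic acid | Cc1c(O)cc(O)c(C(=O)O)c1CCCCCCCCCCCCC(C)C | target

**Step count**

Total step count: 8. Longest linear sequence: 8 steps (from 1 to 13).

**Steps most likely to fail**

Step 5. The cycloaddition may be too slow at the fully substituted C6 terminus, so the propiolate oligomerises before it is captured. Steric pressure at C6 may also override the electronic bias and turn the alkyne round, putting the ester meta to the methoxy group. Fallback: setting out from pyrone 7, the alkyne is replaced by a more reactive, more strongly polarised alkene that carries its own leaving group, methyl 2-chloroacrylate (toluene, BHT, sealed tube, about 130 °C). The same two bonds should form in the same orientation to give the bridged lactone methyl 7-chloro-5-methoxy-6-methyl-1-(13-methyltetradecyl)-3-oxo-2-oxabicyclo[2.2.2]oct-5-ene-7-carboxylate F1. Further heating in o-dichlorobenzene at about 180 °C should expel CO2 and give the diene methyl 1-chloro-4-methoxy-3-methyl-2-(13-methyltetradecyl)cyclohexa-2,4-diene-1-carboxylate F2. Elimination of HCl with DBU then aromatises the ring, and the route is rejoined at benzoate 10.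

Step 7. Palladation at C2 may be slow on this crowded, electron-rich acid, the benzylic C–H bonds of the chain may be activated instead and lead to lactonisation, or the salicylate formed may be over-oxidised or lose CO2 at 115 °C under O2. Fallback: setting out from ester 10, the oxygen is introduced through boron without free acid, oxidant gas or palladium. Ester-directed ortho C–H borylation ([Ir(OMe)(cod)]2, P[3,5-(CF3)2C6H3]3, B2pin2, octane, 80 °C) should give methyl 4-methoxy-3-methyl-2-(13-methyltetradecyl)-6-(4,4,5,5-tetramethyl-1,3,2-dioxaborolan-2-yl)benzoate F3. Oxidation of the C–B bond (NaBO3·4H2O, THF/H2O, rt) then gives methyl 2-hydroxy-4-methoxy-5-methyl-6-(13-methyltetradecyl)benzoate F4. Saponification of this hindered ester (KOH, DMSO/H2O, 80 °C, cold acidification) returns to the route at acid 12.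

Step 8. Protodecarboxylation of the 2,4-dihydroxybenzoic acid may occur under the Lewis and Brønsted acidic conditions of the ether cleavage or during the quench. Fallback: the methyl ether is exchanged for a benzyl ether at the ester stage, where no decarboxylation is possible, so the final unmasking is a neutral hydrogenolysis. Setting out from ester 10, BBr3 (CH2Cl2, −78 → 0 °C) should give methyl 4-hydroxy-3-methyl-2-(13-methyltetradecyl)benzoate F5. Benzylation (BnBr, K2CO3, DMF) gives methyl 4-(benzyloxy)-3-methyl-2-(13-methyltetradecyl)benzoate F6, and saponification (KOH, MeOH/THF/H2O) gives 4-(benzyloxy)-3-methyl-2-(13-methyltetradecyl)benzoic acid F7. Hydroxylation under the conditions of step 7 gives 4-(benzyloxy)-2-hydroxy-5-methyl-6-(13-methyltetradecyl)benzoic acid F8. Hydrogenolysis (H2, Pd/C, EtOAc, rt) removes the benzyl group and arrives at the target 13.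

**Further compounds**

F1 | step 5 | methyl 7-chloro-5-methoxy-6-methyl-1-(13-methyltetradecyl)-3-oxo-2-oxabicyclo[2.2.2]oct-5-ene-7-carboxylate (racemic, C7 epimers) | COC(=O)C1(Cl)CC2C(OC)=C(C)C1(CCCCCCCCCCCCC(C)C)OC2=O
F2 | step 5 | methyl 1-chloro-4-methoxy-3-methyl-2-(13-methyltetradecyl)cyclohexa-2,4-diene-1-carboxylate (racemic) | COC(=O)C1(Cl)CC=C(OC)C(C)=C1CCCCCCCCCCCCC(C)C
F3 | step 7 | methyl 4-methoxy-3-methyl-2-(13-methyltetradecyl)-6-(4,4,5,5-tetramethyl-1,3,2-dioxaborolan-2-yl)benzoate | COC(=O)c1c(B2OC(C)(C)C(C)(C)O2)cc(OC)c(C)c1CCCCCCCCCCCCC(C)C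
F4 | step 7 | methyl 2-hydroxy-4-methoxy-5-methyl-6-(13-methyltetradecyl)benzoate | COC(=O)c1c(O)cc(OC)c(C)c1CCCCCCCCCCCCC(C)C
F5 | step 8 | methyl 4-hydroxy-3-methyl-2-(13-methyltetradecyl)benzoate | COC(=O)c1ccc(O)c(C)c1CCCCCCCCCCCCC(C)C
F6 | step 8 | methyl 4-(benzyloxy)-3-methyl-2-(13-methyltetradecyl)benzoate | COC(=O)c1ccc(OCc2ccccc2)c(C)c1CCCCCCCCCCCCC(C)C
F7 | step 8 | 4-(benzyloxy)-3-methyl-2-(13-methyltetradecyl)benzoic acid | OC(=O)c1ccc(OCc2ccccc2)c(C)c1CCCCCCCCCCCCC(C)C
F8 | step 8 | 4-(benzyloxy)-2-hydroxy-5-methyl-6-(13-methyltetradecyl)benzoic acid | OC(=O)c1c(O)cc(OCc2ccccc2)c(C)c1CCCCCCCCCCCCC(C)C
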